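**Retrosynthetic overview**

1. The last two steps are removal of the two methoxymethyl ethers and, before that, an aromatic Claisen rearrangement of a 3'-O-(1,1-dimethylallyl) ether on ring B, which gives the C2' prenyl group and the free 3'-OH together.
2. Key disconnection: ring C (O1–C2–C3–C4–C4a–C8a) comes from a four-membered (4S)-4-aryl-oxetan-2-one (O1, C2, C3, C4). The two carbons C4a/C8a of a ring-A aryne, already carrying both protected oxygens and the C8 prenyl group, are inserted into its acyl–oxygen bond O1–C4. This is a ring expansion by two atoms that forms O1–C8a and C4–C4a and joins the two halves.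
3. Enabling feature: in ring C the acyl carbon C4 and the ether oxygen O1 sit on the adjacent ring-A carbons C4a and C8a, the 1,2-pattern an aryne delivers. The C5 oxygen next to C4a steers O1 to C8a. The only stereocentre, C2, lies inside the lactone with its C–O bond already made, so it is set beforehand and none of its bonds is touched.
4. The β-lactone comes from methyl 3,4-dihydroxybenzoate (propargyl ether, chromene, 1,1-dimethylallyl ether, Claisen condensation, asymmetric transfer hydrogenation, lactonisation). The aryne precursor comes from phloroglucinol (bis-MOM ether, O-allylation/Claisen for the prenyl group, carbamate-directed ortho-silylation, triflate).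
5. Order of ring formation: ring A is bought, the pyran ring of the chromene is closed in step 8, the oxetanone in step 13, and ring C by expansion in step 14.

Key step: step 14

Remark: atom numbers (O1 to C8a for rings C and A, primed numbers for ring B) follow flavanone numbering; the target is the (2S) enantiomer as encoded in its SMILES; tert-butyl (2-methylbut-3-en-2-yl) carbonate is treated as a purchasable reagent.

**Route**

Step 1
Reactants: 1 phloroglucinol (benzene-1,3,5-triol)
Product: 2 3,5-bis(methoxymethoxy)phenol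
Conditions: MOMCl (2 equiv), i-Pr2NEt, CH2Cl2/DMF, 0 °C
Reagents that add atoms: chloromethyl methyl ether, COCCl
Why: Williamson-type O-alkylation of three equivalent phenols, where only the degree of alkylation has to be controlled by stoichiometry and the mono- and tris-ethers can be separated and recycled.

Step 2
Reactants: 2 3,5-bis(methoxymethoxy)phenol
Product: 3 1,3-bis(methoxymethoxy)-5-[(2-methylbut-3-en-2-yl)oxy]benzene
Conditions: tert-butyl (2-methylbut-3-en-2-yl) carbonate, Pd(PPh3)4 (cat.), THF, 0 °C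
Reagents that add atoms: tert-butyl (2-methylbut-3-en-2-yl) carbonate, C=CC(C)(C)OC(=O)OC(C)(C)C
Why: Tsuji–Trost O-allylation in which the phenoxide attacks the more substituted terminus of the 1,1-dimethylallyl complex of palladium (formed from zerovalent palladium and the carbonate) under kinetic control, which should give the tertiary allyl ether.

Step 3
Reactants: 3 1,3-bis(methoxymethoxy)-5-[(2-methylbut-3-en-2-yl)oxy]benzene
Product: 4 3,5-bis(methoxymethoxy)-2-(3-methylbut-2-en-1-yl)phenol
Conditions: PhMe, 110 °C, sealed tube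
Reagents that add atoms: none
Why: Aromatic Claisen rearrangement, whose [3,3] shift inverts the allyl unit so that the tertiary ether delivers the linear prenyl group to one of the two equivalent ortho positions before tautomerisation restores the phenol.

Step 4
Reactants: 4 3,5-bis(methoxymethoxy)-2-(3-methylbut-2-en-1-yl)phenol
Product: 5 3,5-bis(methoxymethoxy)-2-(3-methylbut-2-en-1-yl)phenyl N-isopropylcarbamate
Conditions: i-PrNCO, Et3N (cat.), CH2Cl2, 23 °C
Reagents that add atoms: isopropyl isocyanate, CC(C)N=C=O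
Why: Addition of the phenol to the isocyanate gives an N-H carbamate, a strong ortho-directing group that can later be removed under mild basic conditions.

Step 5
Reactants: 5 3,5-bis(methoxymethoxy)-2-(3-methylbut-2-en-1-yl)phenyl N-isopropylcarbamate
Product: 9 3,5-bis(methoxymethoxy)-2-(3-methylbut-2-en-1-yl)-6-(trimethylsilyl)phenyl N-isopropylcarbamate, via N-silyl carbamate 6 (not isolated), via aryllithium 7 (not isolated), via bis-silyl carbamate 8 (not isolated)
Conditions: TMSOTf, TMEDA, Et2O, 23 °C; n-BuLi, TMEDA, −78 °C; Me3SiCl, −78 to 23 °C; aq. NaHSO4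
Reagents that add atoms: chlorotrimethylsilane, C[Si](C)(C)Cl
Why: Directed ortho-metalation, in which the N-silylated carbamate and the neighbouring methoxymethoxy group cooperatively direct lithiation to the one ring position between them (the future C4a), the aryllithium is silylated on carbon, and the N-silyl group is lost on aqueous work-up.

Step 6
Reactants: 9 3,5-bis(methoxymethoxy)-2-(3-methylbut-2-en-1-yl)-6-(trimethylsilyl)phenyl N-isopropylcarbamate
Product: 11 3,5-bis(methoxymethoxy)-2-(3-methylbut-2-en-1-yl)-6-(trimethylsilyl)phenyl trifluoromethanesulfonate, via silylphenol 10 (not isolated)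
Conditions: DBU, Et2NH, MeCN, 40 °C; then PhNTf2, 23 °C
Reagents that add atoms: N-phenylbis(trifluoromethanesulfonimide), O=S(=O)(N(c1ccccc1)S(=O)(=O)C(F)(F)F)C(F)(F)F
Why: Base-induced E1cB cleavage of the N-H carbamate (the isocyanate is scavenged by Et2NH) frees the hindered phenoxide, which is sulfonylated in the same flask to give an ortho-silylaryl triflate, the standard fluoride-triggered aryne precursor.

Step 7
Reactants: 12 methyl 3,4-dihydroxybenzoate
Product: 13 methyl 3-hydroxy-4-[(2-methylbut-3-yn-2-yl)oxy]benzoate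
Conditions: 3-chloro-3-methylbut-1-yne, K2CO3 (1 equiv), KI (cat.), acetone, 55 °C
Reagents that add atoms: 3-chloro-3-methylbut-1-yne, C#CC(C)(C)Cl
Why: Williamson etherification with the tertiary propargylic chloride, in which the 4-OH, para to the ester and therefore the more acidic phenol, should be alkylated selectively with one equivalent of base.

Step 8
Reactants: 13 methyl 3-hydroxy-4-[(2-methylbut-3-yn-2-yl)oxy]benzoate
Product: 14 methyl 8-hydroxy-2,2-dimethyl-2H-chromene-6-carboxylate
Conditions: N,N-diethylaniline, 180 °C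
Reagents that add atoms: none
Why: Thermal aryl propargyl ether Claisen rearrangement to the only free ortho position, followed by 1,5-hydrogen shift and oxa-6π electrocyclisation, closes the 2,2-dimethyl-2H-chromene ring.

Step 9
Reactants: 14 methyl 8-hydroxy-2,2-dimethyl-2H-chromene-6-carboxylate
Product: 15 methyl 2,2-dimethyl-8-[(2-methylbut-3-en-2-yl)oxy]-2H-chromene-6-carboxylate
Conditions: tert-butyl (2-methylbut-3-en-2-yl) carbonate, Pd(PPh3)4 (cat.), THF, 0 °C
Reagents that add atoms: tert-butyl (2-methylbut-3-en-2-yl) carbonate, C=CC(C)(C)OC(=O)OC(C)(C)C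
Why: Tsuji–Trost O-allylation at the branched terminus as in step 2, giving a tertiary allyl ether that protects the future 3'-OH, has no allylic hydrogen, and holds the future C2' prenyl group in latent form.

Step 10
Reactants: 15 methyl 2,2-dimethyl-8-[(2-methylbut-3-en-2-yl)oxy]-2H-chromene-6-carboxylate
Product: 16 ethyl 3-{2,2-dimethyl-8-[(2-methylbut-3-en-2-yl)oxy]-2H-chromen-6-yl}-3-oxopropanoate
Conditions: EtOAc, LiN(SiMe3)2 (3 equiv), THF, −78 to 0 °C; aq. NH4Cl
Reagents that add atoms: ethyl acetate, CCOC(C)=O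
Why: Crossed Claisen condensation of the non-enolisable aryl ester with the lithium enolate of ethyl acetate, driven to completion by deprotonation of the β-keto ester by the excess base.

Step 11
Reactants: 16 ethyl 3-{2,2-dimethyl-8-[(2-methylbut-3-en-2-yl)oxy]-2H-chromen-6-yl}-3-oxopropanoate
Product: 17 ethyl (3S)-3-{2,2-dimethyl-8-[(2-methylbut-3-en-2-yl)oxy]-2H-chromen-6-yl}-3-hydroxypropanoate
Conditions: RuCl(p-cymene)[(S,S)-TsDPEN] (1 mol %), HCO2H/Et3N (5:2), DMF, 30 °C
Reagents that add atoms: none
Why: Noyori-type asymmetric transfer hydrogenation of the aryl ketone, where the (S,S)-TsDPEN ruthenium hydride should deliver hydride to the face that gives the (S)-carbinol (aryl versus CH2 discrimination through the CH–π contact with the p-cymene ligand) and leave all alkenes untouched; this step sets the stereocentre that becomes C2 of the target.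

Step 12
Reactants: 17 ethyl (3S)-3-{2,2-dimethyl-8-[(2-methylbut-3-en-2-yl)oxy]-2H-chromen-6-yl}-3-hydroxypropanoate
Product: 18 (3S)-3-{2,2-dimethyl-8-[(2-methylbut-3-en-2-yl)oxy]-2H-chromen-6-yl}-3-hydroxypropanoic acid
Conditions: LiOH, THF/H2O, 0 °C; then 1 M HCl to pH 4, 0 °C
Reagents that add atoms: water (hydroxide from LiOH), O
Why: Saponification of the ethyl ester in which the carbinol centre is not involved, with a cold and only weakly acidic work-up to spare the tertiary allyl aryl ether.

Step 13
Reactants: 18 (3S)-3-{2,2-dimethyl-8-[(2-methylbut-3-en-2-yl)oxy]-2H-chromen-6-yl}-3-hydroxypropanoic acid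
Product: 20 (4S)-4-{2,2-dimethyl-8-[(2-methylbut-3-en-2-yl)oxy]-2H-chromen-6-yl}oxetan-2-one, via mixed anhydride 19 (not isolated)
Conditions: PhSO2Cl, pyridine, 0 °C
Reagents that add atoms: none
Why: Lactonisation by carboxyl activation, in which the β-hydroxyl attacks the sulfonic–carboxylic mixed anhydride in a 4-exo-trig acyl substitution, so the C–O bond at the stereocentre is not broken and the (S) configuration is retained.

Step 14
Reactants: 20 (4S)-4-{2,2-dimethyl-8-[(2-methylbut-3-en-2-yl)oxy]-2H-chromen-6-yl}oxetan-2-one; 11 3,5-bis(methoxymethoxy)-2-(3-methylbut-2-en-1-yl)-6-(trimethylsilyl)phenyl trifluoromethanesulfonate (1.5 equiv)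
Product: 22 (2S)-2-{2,2-dimethyl-8-[(2-methylbut-3-en-2-yl)oxy]-2H-chromen-6-yl}-5,7-bis(methoxymethoxy)-8-(3-methylbut-2-en-1-yl)-2,3-dihydro-4H-chromen-4-one, via aryne 21 (not isolated)
Conditions: CsF, MeCN, 23 °C, slow addition of 11
Reagents that add atoms: none
Why: Proposed new method: fluoride unmasks aryne 21 from 11; the ring oxygen O1 of the strained lactone 20 adds to the aryne carbon that becomes C8a, and the aryl anion thus formed at C4a collapses onto the neighbouring acyl carbon C4 and cleaves the acyl–oxygen bond, so that the two aryne carbons are inserted into the O1–C4 σ bond and the four-membered oxetan-2-one becomes the six-membered chroman-4-one (a fluoride-relayed variant, with reversible opening of 20 to the β-alkoxide acyl fluoride, O-arylation and acyl substitution, leads to the same product). The closest known reaction types are the aryne σ-insertion into the N–C(O) bond of amides and ureas, the aryne C–O insertion of epoxides and of carboxylic acids, and the tandem O-arylation/acyl transfer of salicylates to xanthones; what is new is an ester-type ring oxygen as the donor. Ring C is closed through two bonds, O1–C8a by nucleophilic addition to the aryne and C4–C4a by 4-exo-trig addition of the aryl anion to the carbonyl followed by fragmentation of the four-membered ring (6-exo-trig in the relay pathway). No new stereocentre is formed: C2 is carried over from 20 with retention because none of its four bonds is broken in either pathway. The step needs attack at the aryne carbon remote from the C5 methoxymethoxy group, which the inductive polarisation of a 3-alkoxyaryne secures and the C8 prenyl group opposes only sterically, and it needs the lactone to outrun ene reactions of the aryne, which is why ring B carries its future prenyl group as a 1,1-dimethylallyl ether without allylic hydrogen and a chromene that has none either. The strain of the β-lactone and the formation of an aryl ketone conjugated with two alkoxy groups provide the driving force.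

Step 15
Reactants: 22 (2S)-2-{2,2-dimethyl-8-[(2-methylbut-3-en-2-yl)oxy]-2H-chromen-6-yl}-5,7-bis(methoxymethoxy)-8-(3-methylbut-2-en-1-yl)-2,3-dihydro-4H-chromen-4-one
Product: 23 (2S)-2-[8-hydroxy-2,2-dimethyl-7-(3-methylbut-2-en-1-yl)-2H-chromen-6-yl]-5,7-bis(methoxymethoxy)-8-(3-methylbut-2-en-1-yl)-2,3-dihydro-4H-chromen-4-one
Conditions: PhMe, 110 °C, sealed tube
Reagents that add atoms: none
Why: Aromatic Claisen rearrangement of the tertiary allyl aryl ether to C2', the only free ortho position (C4' carries the chromene oxygen), installs the linear prenyl group and unveils the 3'-OH under neutral thermal conditions that should not touch C2 of the flavanone.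

Step 16
Reactants: 23 (2S)-2-[8-hydroxy-2,2-dimethyl-7-(3-methylbut-2-en-1-yl)-2H-chromen-6-yl]-5,7-bis(methoxymethoxy)-8-(3-methylbut-2-en-1-yl)-2,3-dihydro-4H-chromen-4-one
Product: 24 (2S)-5,7-dihydroxy-2-[8-hydroxy-2,2-dimethyl-7-(3-methylbut-2-en-1-yl)-2H-chromen-6-yl]-8-(3-methylbut-2-en-1-yl)-2,3-dihydro-4H-chromen-4-one (CNP0328260.1)
Conditions: 3 M aq. HCl/MeOH (1:5), 45 °C
Reagents that add atoms: none
Why: Acid-catalysed acetal methanolysis removes both methoxymethyl groups, the chelated 5-O first, under conditions mild enough that the prenyl groups, the chromene and the C2 stereocentre should survive.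

**Compound list**

1 | phloroglucinol (benzene-1,3,5-triol) | Oc1cc(O)cc(O)c1 | starting material
2 | 3,5-bis(methoxymethoxy)phenol | COCOc1cc(O)cc(OCOC)c1 | intermediate
3 | 1,3-bis(methoxymethoxy)-5-[(2-methylbut-3-en-2-yl)oxy]benzene | C=CC(C)(C)Oc1cc(OCOC)cc(OCOC)c1 | intermediate
4 | 3,5-bis(methoxymethoxy)-2-(3-methylbut-2-en-1-yl)phenol | CC(C)=CCc1c(O)cc(OCOC)cc1OCOC | intermediate
5 | 3,5-bis(methoxymethoxy)-2-(3-methylbut-2-en-1-yl)phenyl N-isopropylcarbamate | CC(C)NC(=O)Oc1cc(OCOC)cc(OCOC)c1CC=C(C)C | intermediate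
6 | 3,5-bis(methoxymethoxy)-2-(3-methylbut-2-en-1-yl)phenyl N-isopropyl-N-(trimethylsilyl)carbamate | CC(C)N([Si](C)(C)C)C(=O)Oc1cc(OCOC)cc(OCOC)c1CC=C(C)C | intermediate
7 | {2-[N-isopropyl-N-(trimethylsilyl)carbamoyloxy]-4,6-bis(methoxymethoxy)-3-(3-methylbut-2-en-1-yl)phenyl}lithium | CC(C)N([Si](C)(C)C)C(=O)Oc1c([Li])c(OCOC)cc(OCOC)c1CC=C(C)C | intermediate
8 | 3,5-bis(methoxymethoxy)-2-(3-methylbut-2-en-1-yl)-6-(trimethylsilyl)phenyl N-isopropyl-N-(trimethylsilyl)carbamate | CC(C)N([Si](C)(C)C)C(=O)Oc1c([Si](C)(C)C)c(OCOC)cc(OCOC)c1CC=C(C)C | intermediate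
9 | 3,5-bis(methoxymethoxy)-2-(3-methylbut-2-en-1-yl)-6-(trimethylsilyl)phenyl N-isopropylcarbamate | CC(C)NC(=O)Oc1c([Si](C)(C)C)c(OCOC)cc(OCOC)c1CC=C(C)C | intermediate
10 | 3,5-bis(methoxymethoxy)-2-(3-methylbut-2-en-1-yl)-6-(trimethylsilyl)phenol | Oc1c([Si](C)(C)C)c(OCOC)cc(OCOC)c1CC=C(C)C | intermediate
11 | 3,5-bis(methoxymethoxy)-2-(3-methylbut-2-en-1-yl)-6-(trimethylsilyl)phenyl trifluoromethanesulfonate | CC(C)=CCc1c(OS(=O)(=O)C(F)(F)F)c([Si](C)(C)C)c(OCOC)cc1OCOC | intermediate
12 | methyl 3,4-dihydroxybenzoate | COC(=O)c1ccc(O)c(O)c1 | starting material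
13 | methyl 3-hydroxy-4-[(2-methylbut-3-yn-2-yl)oxy]benzoate | COC(=O)c1ccc(OC(C)(C)C#C)c(O)c1 | intermediate
14 | methyl 8-hydroxy-2,2-dimethyl-2H-chromene-6-carboxylate | COC(=O)c1cc(O)c2c(c1)C=CC(C)(C)O2 | intermediate
15 | methyl 2,2-dimethyl-8-[(2-methylbut-3-en-2-yl)oxy]-2H-chromene-6-carboxylate | COC(=O)c1cc(OC(C)(C)C=C)c2c(c1)C=CC(C)(C)O2 | intermediate
16 | ethyl 3-{2,2-dimethyl-8-[(2-methylbut-3-en-2-yl)oxy]-2H-chromen-6-yl}-3-oxopropanoate | CCOC(=O)CC(=O)c1cc(OC(C)(C)C=C)c2c(c1)C=CC(C)(C)O2 | intermediate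
17 | ethyl (3S)-3-{2,2-dimethyl-8-[(2-methylbut-3-en-2-yl)oxy]-2H-chromen-6-yl}-3-hydroxypropanoate | CCOC(=O)C[C@H](O)c1cc(OC(C)(C)C=C)c2c(c1)C=CC(C)(C)O2 | intermediate
18 | (3S)-3-{2,2-dimethyl-8-[(2-methylbut-3-en-2-yl)oxy]-2H-chromen-6-yl}-3-hydroxypropanoic acid | OC(=O)C[C@H](O)c1cc(OC(C)(C)C=C)c2c(c1)C=CC(C)(C)O2 | intermediate
19 | benzenesulfonic (3S)-3-{2,2-dimethyl-8-[(2-methylbut-3-en-2-yl)oxy]-2H-chromen-6-yl}-3-hydroxypropanoic anhydride | O=C(C[C@H](O)c1cc(OC(C)(C)C=C)c2c(c1)C=CC(C)(C)O2)OS(=O)(=O)c3ccccc3 | intermediate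
20 | (4S)-4-{2,2-dimethyl-8-[(2-methylbut-3-en-2-yl)oxy]-2H-chromen-6-yl}oxetan-2-one | O=C1C[C@H](O1)c2cc(OC(C)(C)C=C)c3c(c2)C=CC(C)(C)O3 | intermediate
21 | 4,6-bis(methoxymethoxy)-3-(3-methylbut-2-en-1-yl)-1,2-didehydrobenzene (aryne) | CC(C)=CCC1=C(OCOC)C=C(OCOC)C#C1 | intermediate
22 | (2S)-2-{2,2-dimethyl-8-[(2-methylbut-3-en-2-yl)oxy]-2H-chromen-6-yl}-5,7-bis(methoxymethoxy)-8-(3-methylbut-2-en-1-yl)-2,3-dihydro-4H-chromen-4-one | C=CC(C)(C)Oc1cc([C@@H]2CC(=O)c3c(OCOC)cc(OCOC)c(CC=C(C)C)c3O2)cc2c1OC(C)(C)C=C2 | intermediate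
23 | (2S)-2-[8-hydroxy-2,2-dimethyl-7-(3-methylbut-2-en-1-yl)-2H-chromen-6-yl]-5,7-bis(methoxymethoxy)-8-(3-methylbut-2-en-1-yl)-2,3-dihydro-4H-chromen-4-one | CC(C)=CCc1c([C@@H]2CC(=O)c3c(OCOC)cc(OCOC)c(CC=C(C)C)c3O2)cc2c(c1O)OC(C)(C)C=C2 | intermediate
24 | (2S)-5,7-dihydroxy-2-[8-hydroxy-2,2-dimethyl-7-(3-methylbut-2-en-1-yl)-2H-chromen-6-yl]-8-(3-methylbut-2-en-1-yl)-2,3-dihydro-4H-chromen-4-one | CC(C)=CCc1c([C@@H]2CC(=O)c3c(O)cc(O)c(CC=C(C)C)c3O2)cc2c(c1O)OC(C)(C)C=C2 | target

**Step count and risks**

Total step count: 16. Longest linear sequence: 10 steps (12 to 24 through steps 7 to 16); the ring-A branch from 1 has 9.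

Steps most likely to fail:

1. Step 14 (Proposed new method). The ester-type ring oxygen may be too weak a donor, so that the aryne is consumed by self-reaction or by ene reaction with prenyl groups. Attack through the carbonyl oxygen, or ionisation of the benzylic C2–O bond to the para-alkoxy-stabilised cation, would erode or invert the configuration. Fluoride may also open the lactone irreversibly. Fallback with known chemistry (aryl ketone synthesis by directed metalation, then Mitsunobu closure of ring C): it sets out from keto ester 16 and carbamate 5 and comes back at 22. Transfer hydrogenation of 16 with the enantiomeric catalyst RuCl(p-cymene)[(R,R)-TsDPEN] should give ethyl (3R)-3-{2,2-dimethyl-8-[(2-methylbut-3-en-2-yl)oxy]-2H-chromen-6-yl}-3-hydroxypropanoate F1. TBSCl/imidazole would convert it into its silyl ether, ethyl (3R)-3-[(tert-butyldimethylsilyl)oxy]-3-{2,2-dimethyl-8-[(2-methylbut-3-en-2-yl)oxy]-2H-chromen-6-yl}propanoate F2, and Me(MeO)NH·HCl/i-PrMgCl into the Weinreb amide (3R)-3-[(tert-butyldimethylsilyl)oxy]-3-{2,2-dimethyl-8-[(2-methylbut-3-en-2-yl)oxy]-2H-chromen-6-yl}-N-methoxy-N-methylpropanamide F3. Aryllithium 7, generated from 5 exactly as in step 5, would be acylated by F3 (Weinreb ketone synthesis) and give after aqueous work-up 2-[(3R)-3-[(tert-butyldimethylsilyl)oxy]-3-{2,2-dimethyl-8-[(2-methylbut-3-en-2-yl)oxy]-2H-chromen-6-yl}propanoyl]-3,5-bis(methoxymethoxy)-6-(3-methylbut-2-en-1-yl)phenyl N-isopropylcarbamate F4. DBU/Et2NH would free the phenol (3R)-3-[(tert-butyldimethylsilyl)oxy]-3-{2,2-dimethyl-8-[(2-methylbut-3-en-2-yl)oxy]-2H-chromen-6-yl}-1-[2-hydroxy-4,6-bis(methoxymethoxy)-3-(3-methylbut-2-en-1-yl)phenyl]propan-1-one F5, and HF·pyridine the carbinol (3R)-3-{2,2-dimethyl-8-[(2-methylbut-3-en-2-yl)oxy]-2H-chromen-6-yl}-3-hydroxy-1-[2-hydroxy-4,6-bis(methoxymethoxy)-3-(3-methylbut-2-en-1-yl)phenyl]propan-1-one F6. PPh3/DIAD (Mitsunobu) would then close ring C by attack of the phenol on the benzylic carbon with inversion, giving 22.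

2. Step 13. The activated β-hydroxy acid, or the electron-rich 4-aryl lactone itself, may fragment with loss of CO2 through the para-alkoxybenzyl cation to the styrene, and the lactone may decompose on silica. Fallback (ketene–aldehyde [2+2] cycloaddition instead of lactonisation, so that no activated acid is present and the stereocentre is set by the cycloaddition catalyst): it sets out from ester 15 and comes back at 20. Reduction with i-Bu2AlH should give {2,2-dimethyl-8-[(2-methylbut-3-en-2-yl)oxy]-2H-chromen-6-yl}methanol F7, and MnO2 the aldehyde 2,2-dimethyl-8-[(2-methylbut-3-en-2-yl)oxy]-2H-chromene-6-carbaldehyde F8. Ketene generated in the flask from acetyl chloride and i-Pr2NEt would then be added at −78 °C under catalysis by an O-trimethylsilyl cinchona alkaloid (quinidine or quinine derivative, whichever pseudoenantiomer gives the 4S lactone) with LiClO4 as co-catalyst, giving 20, which would be used crude in step 14.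

3. Step 5. Lithiation may occur at the wrong site: between the two methoxymethoxy groups (the future C6), or laterally at the benzylic and allylic CH2 of the prenyl group next to the carbamate. Fallback (silicon first, prenyl last, the prenyl group being introduced as an electrophile instead of by Claisen rearrangement, so that steps 2 to 4 are bypassed): it sets out from phenol 2 and comes back at 9. i-PrNCO/Et3N should give 3,5-bis(methoxymethoxy)phenyl N-isopropylcarbamate F9. The silylation protocol of step 5 would give 3,5-bis(methoxymethoxy)-2-(trimethylsilyl)phenyl N-isopropylcarbamate F10, where two equivalent positions flanked by the carbamate compete with one between the ethers and no lateral site exists. A second N-silylation and lithiation at the remaining position next to the carbamate, followed by alkylation of the aryllithium with prenyl bromide, would give 9.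

**Further compounds**

F1 | step 14 | ethyl (3R)-3-{2,2-dimethyl-8-[(2-methylbut-3-en-2-yl)oxy]-2H-chromen-6-yl}-3-hydroxypropanoate | CCOC(=O)C[C@@H](O)c1cc(OC(C)(C)C=C)c2c(c1)C=CC(C)(C)O2
F2 | step 14 | ethyl (3R)-3-[(tert-butyldimethylsilyl)oxy]-3-{2,2-dimethyl-8-[(2-methylbut-3-en-2-yl)oxy]-2H-chromen-6-yl}propanoate | CCOC(=O)C[C@@H](O[Si](C)(C)C(C)(C)C)c1cc(OC(C)(C)C=C)c2c(c1)C=CC(C)(C)O2
F3 | step 14 | (3R)-3-[(tert-butyldimethylsilyl)oxy]-3-{2,2-dimethyl-8-[(2-methylbut-3-en-2-yl)oxy]-2H-chromen-6-yl}-N-methoxy-N-methylpropanamide | CON(C)C(=O)C[C@@H](O[Si](C)(C)C(C)(C)C)c1cc(OC(C)(C)C=C)c2c(c1)C=CC(C)(C)O2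
F4 | step 14 | 2-[(3R)-3-[(tert-butyldimethylsilyl)oxy]-3-{2,2-dimethyl-8-[(2-methylbut-3-en-2-yl)oxy]-2H-chromen-6-yl}propanoyl]-3,5-bis(methoxymethoxy)-6-(3-methylbut-2-en-1-yl)phenyl N-isopropylcarbamate | CC(C)NC(=O)Oc1c(C(=O)C[C@@H](O[Si](C)(C)C(C)(C)C)c2cc(OC(C)(C)C=C)c3c(c2)C=CC(C)(C)O3)c(OCOC)cc(OCOC)c1CC=C(C)C
F5 | step 14 | (3R)-3-[(tert-butyldimethylsilyl)oxy]-3-{2,2-dimethyl-8-[(2-methylbut-3-en-2-yl)oxy]-2H-chromen-6-yl}-1-[2-hydroxy-4,6-bis(methoxymethoxy)-3-(3-methylbut-2-en-1-yl)phenyl]propan-1-one | Oc1c(C(=O)C[C@@H](O[Si](C)(C)C(C)(C)C)c2cc(OC(C)(C)C=C)c3c(c2)C=CC(C)(C)O3)c(OCOC)cc(OCOC)c1CC=C(C)C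
F6 | step 14 | (3R)-3-{2,2-dimethyl-8-[(2-methylbut-3-en-2-yl)oxy]-2H-chromen-6-yl}-3-hydroxy-1-[2-hydroxy-4,6-bis(methoxymethoxy)-3-(3-methylbut-2-en-1-yl)phenyl]propan-1-one | Oc1c(C(=O)C[C@@H](O)c2cc(OC(C)(C)C=C)c3c(c2)C=CC(C)(C)O3)c(OCOC)cc(OCOC)c1CC=C(C)C
F7 | step 13 | {2,2-dimethyl-8-[(2-methylbut-3-en-2-yl)oxy]-2H-chromen-6-yl}methanol | OCc1cc(OC(C)(C)C=C)c2c(c1)C=CC(C)(C)O2
F8 | step 13 | 2,2-dimethyl-8-[(2-methylbut-3-en-2-yl)oxy]-2H-chromene-6-carbaldehyde | O=Cc1cc(OC(C)(C)C=C)c2c(c1)C=CC(C)(C)O2
F9 | step 5 | 3,5-bis(methoxymethoxy)phenyl N-isopropylcarbamate | CC(C)NC(=O)Oc1cc(OCOC)cc(OCOC)c1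
F10 | step 5 | 3,5-bis(methoxymethoxy)-2-(trimethylsilyl)phenyl N-isopropylcarbamate | CC(C)NC(=O)Oc1cc(OCOC)cc(OCOC)c1[Si](C)(C)C
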